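**Retrosynthetic overview**

1. The strategy rests on spiro carbon C2 of pyran ring B, which is also pinane C2'. It holds O1 on the face of the C7' methylene bridge and C3 on the face of the C6' gem-dimethyl bridge, and C3 lies α to C4, which can be a ketone. An aryl nopinyl ether made with inversion from cis-nopinol has its oxygen and its H-2' in exactly these positions.
2. Key disconnection C2–C3: the carbenoid from an ortho-(nopinyloxy)aryl diazomethyl ketone inserts into the C2'–H bond with retention. This closes ring B, the only ring made in the route; aromatic ring A and the pinane are bought.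
3. The diazo ketone comes from a methyl ketone by diazo transfer. The aryl–O–C2' bond comes from Mitsunobu etherification of cis-nopinol with 1-(2,4-difluoro-6-hydroxyphenyl)ethanone, itself made from 3,5-difluorophenol by Fries rearrangement.
4. The two fluorines have three jobs: they are inert toward the carbenoid, they direct lithiation to C6 for the isovaleryl group, and they then leave in an SNAr reaction activated by that C6 ketone.
5. C4=O is removed before any strong base is used, so no β-aryloxy ketone is left that could open ring B and scramble C2. Acids that could ionise the tertiary pinanyl ether are avoided throughout, and C8 is formylated last as the only free ring position.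

Key step: step 5

Remark (assumption on the chemistry): hydride and other nucleophiles are taken to approach C2 of nopinone and its derivatives from the face of the C7 methylene bridge, because the other face is shielded by the syn methyl of the C6 gem-dimethyl bridge. Chroman numbering (O1, C2–C8a) is used, with primed numbers for the pinane.

**Route**

Step 1
Reactants: 1 (+)-nopinone
Product: 2 cis-nopinol [(1R,2R,5S)-6,6-dimethylbicyclo[3.1.1]heptan-2-ol; OH on the gem-dimethyl face]
Conditions: NaBH4, MeOH, 0 °C
Reagents that add atoms: none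
Why: In this borohydride reduction the hydride should add from the C7 face, away from the syn methyl of the gem-dimethyl bridge, so the new carbinol centre C2 carries OH on the gem-dimethyl face (2R), and any minor epimer is removed by chromatography.

Step 2
Reactants: 3 3,5-difluorophenol; 4 acetyl chloride
Product: 6 1-(2,4-difluoro-6-hydroxyphenyl)ethanone, via 3,5-difluorophenyl acetate 5 (not isolated)
Conditions: neat, 50 °C; then AlCl3 (1.5 equiv), 150 °C; then ice/aq. HCl
Reagents that add atoms: none
Why: O-Acetylation followed by a hot AlCl3-mediated Fries rearrangement should place the acetyl group ortho to oxygen as the chelated product, the alternative position between the two fluorines being the less nucleophilic one.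

Step 3
Reactants: 2 cis-nopinol; 6 1-(2,4-difluoro-6-hydroxyphenyl)ethanone
Product: 7 1-[2,4-difluoro-6-[(1R,2S,5S)-6,6-dimethylbicyclo[3.1.1]hept-2-yloxy]phenyl]ethanone (ether oxygen on the C7' face; H-2' on the gem-dimethyl face)
Conditions: PPh3, DIAD, toluene, 0 °C → rt
Reagents that add atoms: none
Why: In this Mitsunobu etherification the acidic, fluorine-activated phenol displaces the oxyphosphonium group of 2 by SN2 attack from the open C7' face, so C2' is inverted to 2S and the aryloxy group ends on the C7' face.

Step 4
Reactants: 7 1-[2,4-difluoro-6-[(1R,2S,5S)-6,6-dimethylbicyclo[3.1.1]hept-2-yloxy]phenyl]ethanone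
Product: 9 2-diazo-1-[2,4-difluoro-6-[(1R,2S,5S)-6,6-dimethylbicyclo[3.1.1]hept-2-yloxy]phenyl]ethanone, via trifluoroacetyl diketone 8 (not isolated)
Conditions: LiN(SiMe3)2, THF, −78 °C; CF3CO2CH2CF3; aq. HCl; then MsN3, Et3N, H2O (1 equiv), MeCN, rt
Reagents that add atoms: 2,2,2-trifluoroethyl trifluoroacetate, O=C(OCC(F)(F)F)C(F)(F)F (its atoms stay only in 8); methanesulfonyl azide, CS(=O)(=O)N=[N+]=[N-]
Why: In this detrifluoroacetylative diazo transfer (Danheiser procedure) the lithium enolate of the methyl ketone is trifluoroacetylated and the activated diketone takes the diazo group from mesyl azide with loss of the trifluoroacetyl group, leaving the ether, the fluorines and C2' untouched.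

Step 5
Reactants: 9 2-diazo-1-[2,4-difluoro-6-[(1R,2S,5S)-6,6-dimethylbicyclo[3.1.1]hept-2-yloxy]phenyl]ethanone
Product: 10 (1'R,2'R,5'S)-5,7-difluoro-6',6'-dimethylspiro[chroman-2,2'-bicyclo[3.1.1]heptan]-4-one (O1 on the C7' face; C3 on the gem-dimethyl face)
Conditions: Rh2(OAc)4 (2 mol %), CH2Cl2, rt, 9 added over 6 h by syringe pump (high dilution)
Reagents that add atoms: none
Why: Rh2(OAc)4, a complex of divalent rhodium, expels N2 from 9, and the electrophilic carbenoid carbon (the future C3) inserts into the C2'–H bond next to the ether oxygen through a three-centre, hydride-transfer-like transition state; the closest known reaction type is the dirhodium tetracarboxylate-catalysed intramolecular C–H insertion of ortho-alkoxyaryl α-diazo ketones to chroman-4-ones. Ring B closes by this 1,6-insertion with C2–C3 as the only new skeletal bond, and the five-membered closure that carbenoids usually prefer has no C–H bond to use because the atom at that distance is O1. The new stereocentre, spiro C2 (= C2'), is controlled by the substrate: a concerted insertion goes with retention, so C3 takes the place of the hydrogen on the gem-dimethyl face and O1 stays on the C7' face as fixed by the inversion in step 3. The step needs site selectivity and chemoselectivity: the C2'–H bond is the only C–H bond that is both activated by oxygen and within reach, the ortho fluorine offers neither a C–H bond nor a group that can shift, and slow addition suppresses carbene dimerisation. The competing path is oxonium ylide formation at O1 followed by 1,2-shift or elimination to a benzofuran-3-one, which a secondary alkyl ether without allyl or benzyl character should undergo only slowly.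

Step 6
Reactants: 10 (1'R,2'R,5'S)-5,7-difluoro-6',6'-dimethylspiro[chroman-2,2'-bicyclo[3.1.1]heptan]-4-one
Product: 11 4-tosylhydrazone of 10
Conditions: TsNHNH2, EtOH, 70 °C
Reagents that add atoms: 4-methylbenzenesulfonohydrazide, Cc1ccc(cc1)S(=O)(=O)NN
Why: Hydrazone condensation at C4 runs under neutral conditions, which avoids both the base-induced retro-oxa-Michael opening of the β-aryloxy ketone that would endanger C2 and the acid that could ionise the tertiary pinanyl ether.

Step 7
Reactants: 11 4-tosylhydrazone of 10
Product: 13 (1'R,2'R,5'S)-5,7-difluoro-6',6'-dimethylspiro[chroman-2,2'-bicyclo[3.1.1]heptane], via N-boryl tosylhydrazide 12 (not isolated)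
Conditions: catecholborane, CHCl3, 0 °C → rt; then NaOAc·3H2O, 60 °C
Reagents that add atoms: catecholborane, B1Oc2ccccc2O1 (its atoms stay only in 12)
Why: In this Kabalka-type tosylhydrazone reduction catecholborane adds hydride to C=N, acetate releases sulfinate, and the resulting alkyl diazene loses N2 to leave C4 as CH2 without strong acid or base.

Step 8
Reactants: 13 (1'R,2'R,5'S)-5,7-difluoro-6',6'-dimethylspiro[chroman-2,2'-bicyclo[3.1.1]heptane]; 14 isovaleraldehyde
Product: 16 1-[(1'R,2'R,5'S)-5,7-difluoro-6',6'-dimethylspiro[chroman-2,2'-bicyclo[3.1.1]heptan]-6-yl]-3-methylbutan-1-ol (carbinol epimers), via aryllithium 15 (not isolated)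
Conditions: LiN(iPr)2, THF, −78 °C; then 14, −78 °C; then H2O
Reagents that add atoms: lithium diisopropylamide, [Li+].CC(C)[N-]C(C)C (lithium stays only in 15)
Why: In this directed ortho-metalation the C6–H flanked by two fluorines is the most acidic arene C–H (C8–H has only one fluorine and the hindered O1 beside it), and the aryllithium, kept at −78 °C to prevent LiF loss to an aryne, adds to the aldehyde to give a carbinol centre whose configuration is erased in step 9.

Step 9
Reactants: 16 carbinol from step 8
Product: 17 1-[(1'R,2'R,5'S)-5,7-difluoro-6',6'-dimethylspiro[chroman-2,2'-bicyclo[3.1.1]heptan]-6-yl]-3-methylbutan-1-one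
Conditions: Dess–Martin periodinane, pyridine, CH2Cl2, 0 °C → rt
Reagents that add atoms: none
Why: Dess–Martin oxidation of the secondary benzylic alcohol should give the aryl ketone under buffered, non-acidic conditions that leave the tertiary ether alone.

Step 10
Reactants: 17 difluoro ketone from step 9; 18 benzyl alcohol (first equivalent, for the C7 benzyloxy group)
Product: 20 1-[(1'R,2'R,5'S)-5,7-bis(benzyloxy)-6',6'-dimethylspiro[chroman-2,2'-bicyclo[3.1.1]heptan]-6-yl]-3-methylbutan-1-one, via monobenzyl ether 19 (not isolated)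
Conditions: BnOH (5 equiv), NaH (3 equiv), THF, 0 °C; then 17, N,N-dimethylacetamide, 70 °C
Reagents that add atoms: benzyl alcohol (second equivalent, for the C5 benzyloxy group; both equivalents react as sodium benzyloxide), OCc1ccccc1
Why: In this twofold nucleophilic aromatic substitution (addition–elimination) each fluorine is ortho to the C6 ketone and meta to the other, so two equivalents of sodium benzyloxide should replace the two fluorides in turn, and with C4 now a methylene no enolate can expel O1, so C2 is safe.

Step 11
Reactants: 20 bis(benzyloxy) ketone from step 10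
Product: 21 1-[(1'R,2'R,5'S)-5,7-dihydroxy-6',6'-dimethylspiro[chroman-2,2'-bicyclo[3.1.1]heptan]-6-yl]-3-methylbutan-1-one
Conditions: H2 (1 atm), Pd/C (10% Pd on carbon), EtOAc, rt
Reagents that add atoms: none
Why: Catalytic hydrogenolysis should cleave both benzyl ethers, while the hindered aryl ketone, which becomes chelated as the phenols are freed, and the saturated pinane are not expected to be reduced at 1 atm if the reaction is stopped after two equivalents of H2.

Step 12
Reactants: 21 dihydroxy ketone from step 11
Product: 23 Euglobal G3, via iminium chloride 22 (not isolated)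
Conditions: POCl3, DMF, MeCN, 0 °C → rt; then aq. NaOAc, rt
Reagents that add atoms: N,N-dimethylformamide, CN(C)C=O; water, O; phosphoryl chloride, O=P(Cl)(Cl)Cl (chloride counter-ion of 22 only)
Why: In this Vilsmeier–Haack formylation C8 is the only unsubstituted position of the acylphloroglucinol-type ring A and is activated by O1 and the C7 hydroxyl, and low temperature with buffered hydrolysis of the iminium salt should spare the side-chain ketone and the tertiary ether.

**Compound list**

1 | (+)-nopinone, (1R,5S)-6,6-dimethylbicyclo[3.1.1]heptan-2-one | O=C1CC[C@H]2C[C@@H]1C2(C)C | starting material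
2 | cis-nopinol, (1R,2R,5S)-6,6-dimethylbicyclo[3.1.1]heptan-2-ol (OH on the gem-dimethyl face) | O[C@@H]1CC[C@H]2C[C@@H]1C2(C)C | intermediate
3 | 3,5-difluorophenol | Oc1cc(F)cc(F)c1 | starting material
4 | acetyl chloride | CC(=O)Cl | starting material
5 | 3,5-difluorophenyl acetate | CC(=O)Oc1cc(F)cc(F)c1 | intermediate (not isolated)
6 | 1-(2,4-difluoro-6-hydroxyphenyl)ethanone | CC(=O)c1c(O)cc(F)cc1F | intermediate
7 | 1-[2,4-difluoro-6-[(1R,2S,5S)-6,6-dimethylbicyclo[3.1.1]hept-2-yloxy]phenyl]ethanone (O on the C7' face) | CC(=O)c1c(F)cc(F)cc1O[C@H]1CC[C@H]2C[C@@H]1C2(C)C | intermediate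
8 | 4,4,4-trifluoro-1-[2,4-difluoro-6-[(1R,2S,5S)-6,6-dimethylbicyclo[3.1.1]hept-2-yloxy]phenyl]butane-1,3-dione | O=C(CC(=O)C(F)(F)F)c1c(F)cc(F)cc1O[C@H]1CC[C@H]2C[C@@H]1C2(C)C | intermediate (not isolated)
9 | 2-diazo-1-[2,4-difluoro-6-[(1R,2S,5S)-6,6-dimethylbicyclo[3.1.1]hept-2-yloxy]phenyl]ethanone | [N-]=[N+]=CC(=O)c1c(F)cc(F)cc1O[C@H]1CC[C@H]2C[C@@H]1C2(C)C | intermediate (key-step precursor)
10 | (1'R,2'R,5'S)-5,7-difluoro-6',6'-dimethylspiro[chroman-2,2'-bicyclo[3.1.1]heptan]-4-one | O=C1C[C@@]2(CC[C@H]3C[C@@H]2C3(C)C)Oc2cc(F)cc(F)c21 | intermediate (key-step product)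
11 | 4-tosylhydrazone of 10 (C=N geometry not defined) | Cc1ccc(cc1)S(=O)(=O)NN=C1C[C@@]2(CC[C@H]3C[C@@H]2C3(C)C)Oc2cc(F)cc(F)c21 | intermediate
12 | N-(1,3,2-benzodioxaborol-2-yl)-N'-tosylhydrazine at C4 of the chroman (C4 epimers) | Cc1ccc(cc1)S(=O)(=O)NN(B1Oc2ccccc2O1)C1C[C@@]2(CC[C@H]3C[C@@H]2C3(C)C)Oc2cc(F)cc(F)c21 | intermediate (not isolated)
13 | (1'R,2'R,5'S)-5,7-difluoro-6',6'-dimethylspiro[chroman-2,2'-bicyclo[3.1.1]heptane] | Fc1cc(F)c2CC[C@@]3(CC[C@H]4C[C@@H]3C4(C)C)Oc2c1 | intermediate
14 | isovaleraldehyde (3-methylbutanal) | CC(C)CC=O | starting material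
15 | 6-lithio derivative of 13 | [Li]c1c(F)cc2c(c1F)CC[C@@]1(CC[C@H]3C[C@@H]1C3(C)C)O2 | intermediate (not isolated)
16 | 1-[(1'R,2'R,5'S)-5,7-difluoro-6',6'-dimethylspiro[chroman-2,2'-bicyclo[3.1.1]heptan]-6-yl]-3-methylbutan-1-ol (carbinol epimers) | CC(C)CC(O)c1c(F)cc2c(c1F)CC[C@@]1(CC[C@H]3C[C@@H]1C3(C)C)O2 | intermediate
17 | 1-[(1'R,2'R,5'S)-5,7-difluoro-6',6'-dimethylspiro[chroman-2,2'-bicyclo[3.1.1]heptan]-6-yl]-3-methylbutan-1-one | CC(C)CC(=O)c1c(F)cc2c(c1F)CC[C@@]1(CC[C@H]3C[C@@H]1C3(C)C)O2 | intermediate
18 | benzyl alcohol | OCc1ccccc1 | starting material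
19 | 7-benzyloxy-5-fluoro analogue of 17 (the less hindered C7–F is expected to react first) | CC(C)CC(=O)c1c(OCc3ccccc3)cc2c(c1F)CC[C@@]1(CC[C@H]3C[C@@H]1C3(C)C)O2 | intermediate (not isolated)
20 | 1-[(1'R,2'R,5'S)-5,7-bis(benzyloxy)-6',6'-dimethylspiro[chroman-2,2'-bicyclo[3.1.1]heptan]-6-yl]-3-methylbutan-1-one | CC(C)CC(=O)c1c(OCc3ccccc3)cc2c(c1OCc1ccccc1)CC[C@@]1(CC[C@H]3C[C@@H]1C3(C)C)O2 | intermediate
21 | 1-[(1'R,2'R,5'S)-5,7-dihydroxy-6',6'-dimethylspiro[chroman-2,2'-bicyclo[3.1.1]heptan]-6-yl]-3-methylbutan-1-one | CC(C)CC(=O)c1c(O)cc2c(c1O)CC[C@@]1(CC[C@H]3C[C@@H]1C3(C)C)O2 | intermediate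
22 | C8 dimethyliminium chloride of 21 | CC(C)CC(=O)c1c(O)c(C=[N+](C)C)c2c(c1O)CC[C@@]1(CC[C@H]3C[C@@H]1C3(C)C)O2.[Cl-] | intermediate (not isolated)
23 | Euglobal G3, (1'R,2'R,5'S)-5,7-dihydroxy-6',6'-dimethyl-6-(3-methylbutanoyl)spiro[chroman-2,2'-bicyclo[3.1.1]heptane]-8-carbaldehyde | CC(C)CC(=O)c1c(O)c(C=O)c2c(c1O)CC[C@@]1(CC[C@H]3C[C@@H]1C3(C)C)O2 | target

**Step count and risks**

Total step count: 12. Longest linear sequence: 11 steps (steps 1 and 3–12 from (+)-nopinone; equally steps 2–12 from 3,5-difluorophenol).

Steps most likely to fail: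

1. Step 5. The carbenoid may fail to reach the C2'–H bond on the face shielded by the syn methyl of the gem-dimethyl bridge. Ylide formation at O1 with 1,2-shift or elimination, carbene dimerisation, or a stepwise hydride transfer with loss of retention would then take over. The fallback sets out from 6 and 1 and returns at 10. A Kabbe condensation (pyrrolidine, MeOH, 60 °C) should give, by aldol condensation, the enone 1-(2,4-difluoro-6-hydroxyphenyl)-2-[(1R,5S)-6,6-dimethylbicyclo[3.1.1]hept-2-ylidene]ethanone F1. Its phenol is expected to close ring B by oxa-Michael addition to the exocyclic carbon from the open C7' face, giving 10, and any spiro epimer would be removed by chromatography. The amine is kept substoichiometric to limit its attack on the fluoroarene.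

2. Step 3. The activated alcohol may eliminate to the alkene, the oxyphosphonium ion next to the cyclobutane may ionise and rearrange, or the chelated phenol may be too poor a nucleophile for the hindered secondary centre. The fallback sets out from 2 and returns at 7. Mitsunobu esterification with 4-nitrobenzoic acid (PPh3, DIAD, THF) should give the inverted ester (1R,2S,5S)-6,6-dimethylbicyclo[3.1.1]hept-2-yl 4-nitrobenzoate F2. Methanolysis (K2CO3, MeOH) frees the inverted alcohol (1R,2S,5S)-6,6-dimethylbicyclo[3.1.1]heptan-2-ol F3, with OH on the C7 face. Its potassium alkoxide (KN(SiMe3)2, toluene/THF, −20 °C) then displaces an ortho fluoride of commercial 2',4',6'-trifluoroacetophenone with retention at C2', giving 7. A para-substituted isomer would be separated.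

3. Step 10. The second substitution may stall once the first benzyloxy group twists the ketone out of conjugation, the ketone enolate may deactivate the ring, or alkoxide may attack the carbonyl and cleave the aryl–acyl bond. The fallback sets out from 13 and returns at 20. Aryllithium 15, made as in step 8, is quenched with DMF to give the aldehyde (1'R,2'R,5'S)-5,7-difluoro-6',6'-dimethylspiro[chroman-2,2'-bicyclo[3.1.1]heptane]-6-carbaldehyde F4. This non-enolisable, coplanar formyl group activates both ortho fluorines more strongly, and sodium benzyloxide (2.5 equiv, THF/N,N-dimethylacetamide, 0 → 40 °C) should give the 5,7-bis(benzyloxy) aldehyde F5. Addition of iBuMgBr (THF, 0 °C) gives the carbinol 1-[5,7-bis(benzyloxy)spirochroman-6-yl]-3-methylbutan-1-ol F6, and Dess–Martin oxidation gives 20.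

**Further compounds**

F1 | step 5 | 1-(2,4-difluoro-6-hydroxyphenyl)-2-[(1R,5S)-6,6-dimethylbicyclo[3.1.1]hept-2-ylidene]ethanone (alkene geometry not defined) | O=C(C=C1CC[C@H]2C[C@@H]1C2(C)C)c1c(O)cc(F)cc1F
F2 | step 3 | (1R,2S,5S)-6,6-dimethylbicyclo[3.1.1]hept-2-yl 4-nitrobenzoate | O=C(O[C@H]1CC[C@H]2C[C@@H]1C2(C)C)c1ccc(cc1)[N+](=O)[O-]
F3 | step 3 | (1R,2S,5S)-6,6-dimethylbicyclo[3.1.1]heptan-2-ol (OH on the C7 face) | O[C@H]1CC[C@H]2C[C@@H]1C2(C)C
F4 | step 10 | (1'R,2'R,5'S)-5,7-difluoro-6',6'-dimethylspiro[chroman-2,2'-bicyclo[3.1.1]heptane]-6-carbaldehyde | O=Cc1c(F)cc2c(c1F)CC[C@@]1(CC[C@H]3C[C@@H]1C3(C)C)O2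
F5 | step 10 | (1'R,2'R,5'S)-5,7-bis(benzyloxy)-6',6'-dimethylspiro[chroman-2,2'-bicyclo[3.1.1]heptane]-6-carbaldehyde | O=Cc1c(OCc3ccccc3)cc2c(c1OCc1ccccc1)CC[C@@]1(CC[C@H]3C[C@@H]1C3(C)C)O2
F6 | step 10 | 1-[(1'R,2'R,5'S)-5,7-bis(benzyloxy)-6',6'-dimethylspiro[chroman-2,2'-bicyclo[3.1.1]heptan]-6-yl]-3-methylbutan-1-ol (carbinol epimers) | CC(C)CC(O)c1c(OCc3ccccc3)cc2c(c1OCc1ccccc1)CC[C@@]1(CC[C@H]3C[C@@H]1C3(C)C)O2
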